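The numbers were set for the occasion; no experiment stands behind them.

Amounts first: each flask takes the same substrate and the same free catalyst, and I want the target each holds at its end or outlet.

    substrate + free catalyst → catalyst intermediate A (k1 = 16 L mol⁻¹ min⁻¹)
    catalyst intermediate A → catalyst intermediate B (k2 = 4.3 min⁻¹)
    catalyst intermediate B → free catalyst + target (k3 = 53 min⁻¹)
    2 catalyst intermediate A → spent catalyst (k4 = 20 L mol⁻¹ min⁻¹)
    substrate + target → side product (k5 = 0.0037 L mol⁻¹ min⁻¹)

in all of them: free catalyst 1.5 mM
- teal: substrate 0.49 M (fed, over 3.20 h); time 4.0 h; all but substrate at the start; substrate goes in evenly over 3.20 h, the run ends at 4.0 h
- red: substrate 0.49 M; a single well-mixed tank run continuously and read at steady state, 4.0 h in it on average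
- green: substrate 0.49 M; time 4.0 h; everything together in a closed stirred flask, run for 4.0 h

- percent here means substrate units held: one spent catalyst or side product counts as two
- a step written with two of one species runs at k times the square of its concentration and takes two of it each time
- the stated concentrations are those of everything mixed, before any reaction; amounts are the same in each set-up
- the feed brings no volume worth counting
- run time (teal): 4.0 h

* order of the set-ups by the amount of target at the outlet or at the end, in percent of the substrate put in, highest first (teal / red / green)
* amount of target at the outlet or at the end, in percent of the substrate put in, teal
* amount of target at the outlet or at the end, in percent of the substrate put in, red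
* amount of target at the outlet or at the end, in percent of the substrate put in, green

If the whole catalyst charge stood as catalyst intermediate A, its first half-life by pairing off would be 16.7 min, shorter than the run, so catalyst loss enters my reckoning. Intermediate A forms with substrate and moves on at 4.3 min⁻¹. At a substrate level S it therefore holds a share S/(S + 0.269 M) of the working catalyst, meaning free catalyst plus intermediate A. I replace the substrate curve by a mean, hold that share constant, and reckon the reach of each flask. In the closed flasks this comes from integrating the loss; in the tank, from balancing loss against outflow. Side loss is 0.0037 L mol⁻¹ min⁻¹ times mean substrate, mean target and time, with mean target at half the reach in the teal and green flasks and the whole reach in the tank.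

- teal: mean substrate 0.122 M, share 31.3%, reach 61.7%, side loss 3.35%, target 58.3%
- green: mean substrate 0.245 M, share 47.7%, reach 66.8%, side loss 7.27%, target 59.6%
- red: tank substrate 0.163 M, share 37.8%, reach 59.1%, side loss 8.58%, target 50.6%

Teal's reach, the percentage of the substrate charge its working catalyst carries round during the run, stands below green's. Green's side loss is larger, which brings the two close, with green ahead by 1.3 percentage points. Red comes last.

The forecast differs from me at the top: it gives teal > green > red, with teal 57%, green 52.5% and red 51.3%, on the ground that “Feeding keeps substrate and A low, which spares both catalyst and target and puts teal first”.

The flask gives teal > green > red: teal 58.5%, green 54.3%, red 51.1%, each inside the forecast's range. Green ends with side product 15.6%, half of which passed through the round as target, so its round carried 62.1%, below my reach by 4.7 points. By the same count teal's round carried 63.0%, above my reach of 61.7% by 1.3 points.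

For teal's neighbour charged with 9.0 × 10⁻⁴ M of free catalyst, at teal's share, the reach is 43.0%. That flask holds target 42.5% and side product 8.61%, so its round carried 46.8%.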